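Numbering (target): C1 ring CH bearing the side chain, C4 CHMe, C5 spiro C, C6 allylic CH2, C7 =CH, C8 =C(CO2Me), C9 CHOH, C10 CH2; side chain C2' CHMe, C3', C4', C5' C=O.
Cuts, in retrosynthetic order: C3'–C4' (Wittig), C8–CO2Me (carbonylation), removal of C8 from ring C5–C10 (one-carbon ring expansion read backwards), C6–C7 (aldol condensation), C5–C10 (enolate alkylation).
Forward: the cyclopentane C1–C5 is bought inside nepetalactone. Its δ-lactone stays as a temporary ring until C5 is quaternary. A second five-membered ring (C5, C6, C7, C9, C10) is then closed and enlarged to the six-membered ring by insertion of C8.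
Enabling feature: in ring C5–C10 the sp2 carbon C8 lies between the oxygenated C9 and the olefinic C7, and C6 and C10 are plain CH2 groups. Without C8 the ring is a spiro[4.4]nonan-2-one whose only accessible enol ether is C9=C7, because C10 is neopentyl to C5, so a C–Br unit can be inserted exactly there.
Stereochemistry: C1 and C4 come from nepetalactone, C2' from convex-face hydrogenation, C5 from convex-face alkylation of the cis-fused lactone enolate, and C9 from CBS reduction (reagent control).
Helpers and their removal: lactone ring (opened in step 5), two TMS groups (lost in step 7), bromine on C8 (exchanged for CO2Me in step 9).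

Key step: step 7

Assumption: (4aS,7S,7aR)-nepetalactone, the main constituent of commercial catnip oil and also sold pure, is taken as a commercial starting material.

Step 1
Reactants: 1 (4aS,7S,7aR)-nepetalactone
Product: 2 (4S,4aR,7S,7aR)-dihydronepetalactone
Conditions: H2 (3 atm), 5% Pd/SrCO3, EtOH, rt
Reagents that add atoms: none
Why: Heterogeneous hydrogenation of the enol-ether C3=C4 bond should occur on the convex face of the cis-fused bicycle (the face of H-4a and H-7a), which sets C4 as S, the future C2'.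

Step 2
Reactants: 2 (4S,4aR,7S,7aR)-dihydronepetalactone; 3 3-bromo-2-methylprop-1-ene
Product: 4 (4S,4aR,7S,7aR)-4,7-dimethyl-7a-(2-methylallyl)hexahydrocyclopenta[c]pyran-1(3H)-one
Conditions: LDA, THF, −78 °C; then 3, DMPU, −78 → −20 °C
Reagents that add atoms: none
Why: Alkylation of a ring-fusion lactone enolate with an allylic halide should occur on the convex face, anti to pyran carbons C3/C4 and the axial C4 methyl, so the cis fusion is kept and the quaternary centre (future C5) carries the carbonyl carbon (future C6) on the side-chain face and the new CH2 (future C10) on the face of the ring methyl.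

Step 3
Reactants: 4 (4S,4aR,7S,7aR)-4,7-dimethyl-7a-(2-methylallyl)hexahydrocyclopenta[c]pyran-1(3H)-one
Product: 5 (4S,4aR,7S,7aR)-4,7-dimethyl-7a-(2-methylallyl)octahydrocyclopenta[c]pyran-1-ol
Conditions: DIBAL-H (1.1 equiv), CH2Cl2, −78 °C; aq. Rochelle salt
Reagents that add atoms: none
Why: Partial reduction of a δ-lactone with DIBAL-H stops at the aluminium hemiacetal at low temperature, and the anomeric centre is of no consequence.

Step 4
Reactants: 5 (4S,4aR,7S,7aR)-4,7-dimethyl-7a-(2-methylallyl)octahydrocyclopenta[c]pyran-1-ol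
Product: 6 1-[(4S,4aR,7S,7aR)-1-hydroxy-4,7-dimethylhexahydrocyclopenta[c]pyran-7a(1H)-yl]propan-2-one
Conditions: O3, CH2Cl2–MeOH, −78 °C; then Me2S, → rt
Reagents that add atoms: ozone, [O-][O+]=O
Why: Ozonolysis with reductive work-up cleaves the only C=C bond to the methyl ketone (C9 carbonyl, C7 methyl) and leaves the lactol untouched.

Step 5
Reactants: 6 1-[(4S,4aR,7S,7aR)-1-hydroxy-4,7-dimethylhexahydrocyclopenta[c]pyran-7a(1H)-yl]propan-2-one
Product: 9 (5S,6R,9S)-6-[(2S)-1-hydroxypropan-2-yl]-9-methylspiro[4.4]nonan-2-one, via spiro enone 7 (not isolated), via oxa-Michael keto ether 8 (not isolated)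
Conditions: KOH, MeOH, 60 °C; then 10% Pd/C, H2 (1 atm), same pot, 40 °C
Reagents that add atoms: none
Why: Base opens the lactol, the 4-oxopentanal unit undergoes intramolecular aldol condensation to the 4,4-disubstituted cyclopentenone 7, the freed alkoxide adds back reversibly (oxa-Michael) to give 8, and catalytic hydrogenation of 7 in the same basic medium should drain this equilibrium to 9 without forming a stereocentre.

Step 6
Reactants: 9 (5S,6R,9S)-6-[(2S)-1-hydroxypropan-2-yl]-9-methylspiro[4.4]nonan-2-one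
Product: 10 trimethyl{[(5S,6R,9S)-9-methyl-6-{(2S)-1-[(trimethylsilyl)oxy]propan-2-yl}spiro[4.4]non-2-en-2-yl]oxy}silane
Conditions: LDA (2.3 equiv), THF, −78 °C; TMSCl (2.5 equiv), −78 → 0 °C
Reagents that add atoms: chlorotrimethylsilane, C[Si](C)(C)Cl
Why: Kinetic enolisation and O-silylation should take the proton from the open α-CH2 (future C7) because the other α-CH2 (future C10) is neopentyl to the spiro carbon and shielded by the ring methyl; the alkoxide is silylated in the same operation.

Step 7
Reactants: 10 trimethyl{[(5S,6R,9S)-9-methyl-6-{(2S)-1-[(trimethylsilyl)oxy]propan-2-yl}spiro[4.4]non-2-en-2-yl]oxy}silane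
Product: 13 (1R,4S,5S)-8-bromo-1-[(2S)-1-hydroxypropan-2-yl]-4-methylspiro[4.5]dec-7-en-9-one, via dibromocyclopropane 11 (not isolated), via bromoenone silyl ether 12 (not isolated)
Conditions: CHBr3, KOt-Bu, pentane, −25 °C → rt; then 1 M HCl, THF, rt
Reagents that add atoms: bromoform, BrC(Br)Br
Why: Dibromocarbene, formed by α-elimination from bromoform, adds in a concerted [2+1] cheletropic step to the only C=C bond, the electron-rich silyl enol ether C9=C7, and so closes the three-membered ring C7–C8–C9 of 11, whose two ring-fusion centres are transient, so the face of attack does not matter. In this strained 1-siloxy-6,6-dibromobicyclo[3.1.0]hexane the endo bromide leaves while the internal C7–C9 bond opens by a disrotatory 2π-electrocyclic process (Woodward–Hoffmann–DePuy rule) pushed by the siloxy oxygen, and loss of Me3SiBr from the 2-bromo-1-siloxyallyl cation gives the 2-bromocyclohex-2-enone. The closest known reaction type is the dihalocarbene ring enlargement of cyclic trimethylsilyl enol ethers to 2-halocycloalk-2-enones. No lasting stereocentre is created and C1, C4, C5 and C2' are untouched. The selectivity needed is regiochemical, since C8 must enter between C9 and C7 and not between C9 and C10, and it is fixed by the position of the enol ether double bond made in step 6. In one operation the step sets the ring size, places the C7=C8 double bond, keeps oxygen on C9 and leaves on C8 a bromine that makes the ketone a good CBS substrate and is later exchanged for the ester carbon.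

Step 8
Reactants: 13 (1R,4S,5S)-8-bromo-1-[(2S)-1-hydroxypropan-2-yl]-4-methylspiro[4.5]dec-7-en-9-one
Product: 14 (1R,4S,5S,9S)-8-bromo-1-[(2S)-1-hydroxypropan-2-yl]-4-methylspiro[4.5]dec-7-en-9-ol
Conditions: (R)-Me-CBS (20 mol %), BH3·SMe2 (excess), THF, −30 °C; MeOH quench
Reagents that add atoms: none
Why: In the Corey–Bakshi–Shibata reduction of a 2-bromoenone the bromovinyl side acts as the large group, so the (R)-catalyst should deliver the (9S)-carbinol under reagent control, and the free primary alcohol only consumes borane.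

Step 9
Reactants: 14 (1R,4S,5S,9S)-8-bromo-1-[(2S)-1-hydroxypropan-2-yl]-4-methylspiro[4.5]dec-7-en-9-ol
Product: 15 methyl (1R,4S,5S,9S)-9-hydroxy-1-[(2S)-1-hydroxypropan-2-yl]-4-methylspiro[4.5]dec-7-ene-8-carboxylate
Conditions: Pd(OAc)2 (5 mol %), dppp, CO (1 atm), Et3N, MeOH–DMF, 70 °C
Reagents that add atoms: carbon monoxide, [C-]#[O+]; methanol, CO
Why: Palladium-catalysed methoxycarbonylation (oxidative addition into the vinyl C–Br bond, CO insertion, methanolysis) replaces bromine by the ester with retention of the double bond, and methanol as solvent should outrun attack by either hydroxyl group.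

Step 10
Reactants: 16 1-bromo-3-methylbutan-2-one; 17 triphenylphosphine
Product: 19 3-methyl-1-(triphenyl-λ5-phosphanylidene)butan-2-one, via phosphonium bromide 18 (not isolated)
Conditions: toluene, 80 °C; then aq. NaOH, CH2Cl2, rt
Reagents that add atoms: none
Why: SN2 quaternisation of the phosphine by the α-bromoketone followed by deprotonation gives the stabilised acyl ylide.

Step 11
Reactants: 15 methyl (1R,4S,5S,9S)-9-hydroxy-1-[(2S)-1-hydroxypropan-2-yl]-4-methylspiro[4.5]dec-7-ene-8-carboxylate; 19 3-methyl-1-(triphenyl-λ5-phosphanylidene)butan-2-one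
Product: 21 methyl (1R,4S,5S,9S)-9-hydroxy-4-methyl-1-[(2R,3E)-6-methyl-5-oxohept-3-en-2-yl]spiro[4.5]dec-7-ene-8-carboxylate, via aldehyde 20 (not isolated)
Conditions: TEMPO (10 mol %), PhI(OAc)2, CH2Cl2, rt; then 19, rt → 40 °C
Reagents that add atoms: none
Why: TEMPO/PhI(OAc)2 oxidises the primary alcohol in preference to the hindered, electron-poor secondary allylic alcohol, and Wittig olefination in the same pot with the stabilised ylide should give the E-enone without isolating the epimerisable α-branched aldehyde.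

Step 12
Reactants: 21 methyl (1R,4S,5S,9S)-9-hydroxy-4-methyl-1-[(2R,3E)-6-methyl-5-oxohept-3-en-2-yl]spiro[4.5]dec-7-ene-8-carboxylate
Product: 22 methyl (1R,4S,5S,9S)-9-hydroxy-4-methyl-1-[(2R)-6-methyl-5-oxoheptan-2-yl]spiro[4.5]dec-7-ene-8-carboxylate
Conditions: H2 (1 atm), RhCl(PPh3)3 (5 mol %), benzene–EtOH, rt
Reagents that add atoms: none
Why: Homogeneous hydrogenation with Wilkinson's catalyst should reduce the accessible 1,2-disubstituted enone C=C bond and leave the trisubstituted ring enoate, the ketone and the allylic alcohol untouched.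

Compound list
1 | (4aS,7S,7aR)-nepetalactone | C[C@H]1CC[C@H]2[C@@H]1C(=O)OC=C2C | starting material
2 | (4S,4aR,7S,7aR)-dihydronepetalactone | C[C@H]1CC[C@H]2[C@@H]1C(=O)OC[C@H]2C | intermediate
3 | 3-bromo-2-methylprop-1-ene (methallyl bromide) | C=C(C)CBr | starting material
4 | (4S,4aR,7S,7aR)-4,7-dimethyl-7a-(2-methylallyl)hexahydrocyclopenta[c]pyran-1(3H)-one | C[C@H]1CC[C@H]2[C@]1(CC(C)=C)C(=O)OC[C@H]2C | intermediate
5 | (4S,4aR,7S,7aR)-4,7-dimethyl-7a-(2-methylallyl)octahydrocyclopenta[c]pyran-1-ol (lactol, both anomers) | C[C@H]1CC[C@H]2[C@]1(CC(C)=C)C(O)OC[C@H]2C | intermediate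
6 | 1-[(4S,4aR,7S,7aR)-1-hydroxy-4,7-dimethylhexahydrocyclopenta[c]pyran-7a(1H)-yl]propan-2-one (keto lactol, both anomers) | C[C@H]1CC[C@H]2[C@]1(CC(C)=O)C(O)OC[C@H]2C | intermediate
7 | (5S,6R,9S)-6-[(2S)-1-hydroxypropan-2-yl]-9-methylspiro[4.4]non-3-en-2-one | C[C@H]1CC[C@H]([C@H](C)CO)[C@@]12CC(=O)C=C2 | intermediate
8 | tricyclic keto ether, formed when the side-chain oxygen of 7 adds to the enone β-carbon (future C6) on the face of C1 | C[C@H]1CC[C@@H]2[C@H](C)CO[C@H]3CC(=O)C[C@@]123 | intermediate
9 | (5S,6R,9S)-6-[(2S)-1-hydroxypropan-2-yl]-9-methylspiro[4.4]nonan-2-one | C[C@H]1CC[C@H]([C@H](C)CO)[C@@]12CC(=O)CC2 | intermediate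
10 | trimethyl{[(5S,6R,9S)-9-methyl-6-{(2S)-1-[(trimethylsilyl)oxy]propan-2-yl}spiro[4.4]non-2-en-2-yl]oxy}silane | C[C@H]1CC[C@H]([C@H](C)CO[Si](C)(C)C)[C@@]12CC(O[Si](C)(C)C)=CC2 | intermediate
11 | dibromocarbene adduct of 10 (spiro-fused 6,6-dibromo-1-(trimethylsiloxy)bicyclo[3.1.0]hexane, cyclopropane face undefined) | C[C@H]1CC[C@H]([C@H](C)CO[Si](C)(C)C)[C@@]12CC3(O[Si](C)(C)C)C(C2)C3(Br)Br | intermediate
12 | trimethylsilyl ether of 13 | C[C@H]1CC[C@H]([C@H](C)CO[Si](C)(C)C)[C@@]12CC(=O)C(Br)=CC2 | intermediate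
13 | (1R,4S,5S)-8-bromo-1-[(2S)-1-hydroxypropan-2-yl]-4-methylspiro[4.5]dec-7-en-9-one | C[C@H]1CC[C@H]([C@H](C)CO)[C@@]12CC(=O)C(Br)=CC2 | intermediate
14 | (1R,4S,5S,9S)-8-bromo-1-[(2S)-1-hydroxypropan-2-yl]-4-methylspiro[4.5]dec-7-en-9-ol | C[C@H]1CC[C@H]([C@H](C)CO)[C@@]12C[C@H](O)C(Br)=CC2 | intermediate
15 | methyl (1R,4S,5S,9S)-9-hydroxy-1-[(2S)-1-hydroxypropan-2-yl]-4-methylspiro[4.5]dec-7-ene-8-carboxylate | C[C@H]1CC[C@H]([C@H](C)CO)[C@@]12C[C@H](O)C(C(=O)OC)=CC2 | intermediate
16 | 1-bromo-3-methylbutan-2-one | CC(C)C(=O)CBr | starting material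
17 | triphenylphosphine | c1ccc(cc1)P(c1ccccc1)c1ccccc1 | starting material
18 | (3-methyl-2-oxobutyl)triphenylphosphonium bromide | CC(C)C(=O)C[P+](c1ccccc1)(c1ccccc1)c1ccccc1.[Br-] | intermediate
19 | 3-methyl-1-(triphenyl-λ5-phosphanylidene)butan-2-one | CC(C)C(=O)C=P(c1ccccc1)(c1ccccc1)c1ccccc1 | intermediate
20 | methyl (1R,4S,5S,9S)-9-hydroxy-4-methyl-1-[(2S)-1-oxopropan-2-yl]spiro[4.5]dec-7-ene-8-carboxylate | C[C@H]1CC[C@H]([C@H](C)C=O)[C@@]12C[C@H](O)C(C(=O)OC)=CC2 | intermediate
21 | methyl (1R,4S,5S,9S)-9-hydroxy-4-methyl-1-[(2R,3E)-6-methyl-5-oxohept-3-en-2-yl]spiro[4.5]dec-7-ene-8-carboxylate | C[C@H]1CC[C@H]([C@H](C)/C=C/C(=O)C(C)C)[C@@]12C[C@H](O)C(C(=O)OC)=CC2 | intermediate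
22 | methyl (1R,4S,5S,9S)-9-hydroxy-4-methyl-1-[(2R)-6-methyl-5-oxoheptan-2-yl]spiro[4.5]dec-7-ene-8-carboxylate (CNP0116894.1) | COC(=O)C1=CC[C@@]2(C[C@@H]1O)[C@@H]([C@H](C)CCC(=O)C(C)C)CC[C@@H]2C | target

Total step count: 12. Longest linear sequence: 11 (steps 1–9, 11 and 12; step 10 is a side branch).

Steps most likely to fail

Step 2. The crowded tertiary enolate may alkylate sluggishly (proton return, O-alkylation), and the ring methyl next to the reacting carbon may erode the convex-face preference. The fallback sets out from 2 and comes back at 6. It makes the C5–C10 bond by carbenoid addition to an enol ether instead of by enolate alkylation. DIBAL-H reduction of 2 gives dihydronepetalactol F1. Dehydration with MsCl/Et3N gives the bicyclic enol ether F2. Rh2(OAc)4-catalysed addition of diazoacetone (from acetyl chloride and TMSCHN2) to the convex face gives the alkoxycyclopropyl ketone F3. Dilute aqueous HCl in THF then opens this donor–acceptor cyclopropane to keto lactol 6.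

Step 5. The aldol closure on the hindered lactol may be slow. The oxa-Michael adduct may also be so favoured, and its reversal so slow under the hydrogenation conditions, that conversion stalls. The fallback sets out from 5 and comes back at 9. It masks the hydroxyl group before the enone exists. Ring-opening silylation of lactol 5 (TBSCl, imidazole, DMF) gives the silyloxy aldehyde F4, and ozonolysis gives the keto aldehyde F5. KOH/MeOH closes the silyl-protected spiro enone F6, H2 over Pd/C gives the silyl-protected spiro ketone F7, and TBAF releases 9.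

Step 7. tert-Butoxide may desilylate the enol ether before carbene transfer, or carbene transfer may be incomplete, so that ketone 9 is returned. The fallback sets out from 10 and comes back at 15. It keeps the one-carbon enlargement of the same ring but inserts CH2 and adds the halogen afterwards. Simmons–Smith cyclopropanation (Et2Zn, CH2I2) of 10 gives the siloxycyclopropane F8. FeCl3 in DMF opens the internal bond oxidatively (Saegusa ring expansion) to the β-chloro ketone F9. NaOAc in MeOH eliminates HCl to the spiro cyclohexenone F10, and I2/pyridine gives the 2-iodoenone F11. (R)-CBS reduction gives the iodo allylic alcohol F12, and the carbonylation conditions of step 9 convert it into 15.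

Further compounds
F1 | step 2 | (4S,4aR,7S,7aR)-4,7-dimethyloctahydrocyclopenta[c]pyran-1-ol (dihydronepetalactol, both anomers) | C[C@H]1CC[C@H]2[C@@H]1C(O)OC[C@H]2C
F2 | step 2 | (4S,4aR,7S)-4,7-dimethyl-3,4,4a,5,6,7-hexahydrocyclopenta[c]pyran | C[C@H]1CC[C@H]2C1=COC[C@H]2C
F3 | step 2 | acetylcyclopropane fused across C1–C7a of F2 on the convex face (acetyl-bearing carbon undefined) | C[C@H]1CC[C@H]2[C@@]13C(C(C)=O)[C@@H]3OC[C@H]2C
F4 | step 5 | (1R,2R,5S)-2-[(2S)-1-(tert-butyldimethylsilyloxy)propan-2-yl]-5-methyl-1-(2-methylallyl)cyclopentane-1-carbaldehyde | C[C@H]1CC[C@H]([C@H](C)CO[Si](C)(C)C(C)(C)C)[C@]1(CC(C)=C)C=O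
F5 | step 5 | corresponding 1-(2-oxopropyl)cyclopentane-1-carbaldehyde | C[C@H]1CC[C@H]([C@H](C)CO[Si](C)(C)C(C)(C)C)[C@]1(CC(C)=O)C=O
F6 | step 5 | tert-butyldimethylsilyl ether of 7 | C[C@H]1CC[C@H]([C@H](C)CO[Si](C)(C)C(C)(C)C)[C@@]12CC(=O)C=C2
F7 | step 5 | tert-butyldimethylsilyl ether of 9 | C[C@H]1CC[C@H]([C@H](C)CO[Si](C)(C)C(C)(C)C)[C@@]12CC(=O)CC2
F8 | step 7 | methylene adduct of 10 (spiro-fused 1-(trimethylsiloxy)bicyclo[3.1.0]hexane, cyclopropane face undefined) | C[C@H]1CC[C@H]([C@H](C)CO[Si](C)(C)C)[C@@]12CC3(O[Si](C)(C)C)CC3C2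
F9 | step 7 | (1R,4S,5R)-7-chloro-1-[(2S)-1-hydroxypropan-2-yl]-4-methylspiro[4.5]decan-9-one (C7 undefined) | C[C@H]1CC[C@H]([C@H](C)CO)[C@@]12CC(=O)CC(Cl)C2
F10 | step 7 | (1R,4S,5S)-1-[(2S)-1-hydroxypropan-2-yl]-4-methylspiro[4.5]dec-7-en-9-one | C[C@H]1CC[C@H]([C@H](C)CO)[C@@]12CC(=O)C=CC2
F11 | step 7 | (1R,4S,5S)-1-[(2S)-1-hydroxypropan-2-yl]-8-iodo-4-methylspiro[4.5]dec-7-en-9-one | C[C@H]1CC[C@H]([C@H](C)CO)[C@@]12CC(=O)C(I)=CC2
F12 | step 7 | (1R,4S,5S,9S)-1-[(2S)-1-hydroxypropan-2-yl]-8-iodo-4-methylspiro[4.5]dec-7-en-9-ol | C[C@H]1CC[C@H]([C@H](C)CO)[C@@]12C[C@H](O)C(I)=CC2
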